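The constants, given at 25 °C, describe substrate dosed steadily into a stirred flask. There it passes through catalyst intermediate to target, or goes two at a time to homo dimer, while target turns reversibly into isomer of the product.

| flask | substrate | free catalyst | temperature | time |
|---|---|---|---|---|
| north | 0.50 mM (fed, over 40 s) | 0.25 µM | −15 °C | 40 s |
| north-west | 0.50 mM (fed, over 40 s) | 0.25 µM | 5 °C | 40 s |
| east | 0.50 mM (fed, over 40 s) | 0.25 µM | 25 °C | 40 s |

- the best flask by amount of target, in percent of the substrate charged; "all alike" if 1.5 percentage points covers them all (north / north-west / east / all alike)
- amount of target at the end, in percent of the substrate charged, north
- amount of target at the end, in percent of the substrate charged, north-west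
- amount of target at the end, in percent of the substrate charged, east

- in percentages every species weighs as the substrate in it: one homo dimer counts as two
- two of one species on the left: rate k times its square, two consumed each time
- constants are those at 25 °C; use the activation energies and enthalpies for any other temperature

    substrate + free catalyst → catalyst intermediate (k1 = 1.9 × 10⁵ /M/s, Ea1 = 18.0 kJ/mol)
    catalyst intermediate → free catalyst + target (k2 = 440 /s, Ea2 = 64.0 kJ/mol)
    2 substrate → homo dimer (k3 = 770 /M/s, Ea3 = 39.0 kJ/mol)
    target ⇌ isomer of the product (K4 = 11, k4 = 0.090 /s, Ea4 = 80.0 kJ/mol, ΔH4 = 9.00 kJ/mol)
    (constants at 25 °C)

We keep a ledger by hand for the north-west flask, whose relaxation half-life we have, and we work with the fraction left, not the fraction made.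

1. Substrate is the limiting reagent, since free catalyst returns at each turn. The catalyst can hold at most 0.0500% of the charge, so we leave that entry out.

2. Three entries remain: c(substrate), 2·c(homo dimer) and the product made, which we count as target plus isomer of the product.

3. Target and isomer of the product relax towards each other with a half-life of 70.1 s, both directions together.

4. We take the product as made at a steady rate over 40 s, so its average age at the end is 20.0 s.

5. The kept fraction, the share of product made that is still target at the end, is one half raised to the power of that age over the half-life, or 82.1%. We treat the loss as running towards nothing, which leaves the equilibrium share out and puts this figure a little low.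

6. The books close with c(target) = kept fraction × (charge − c(substrate) − 2·c(homo dimer)). Our reckoning stops here: the first two entries are still to be found.

The forecast chooses north-west, with 8.4% in north, 17.6% in north-west and 8.4% in east. Of north-west it says: “About 13% isomerises, leaving about 88 µM, or 17.6%.” Our own step gives a loss of 17.9%, not the forecast's 13%.

The simulation gives north-west as the best flask, with 17.7% against 8.42% in north and 8.41% in east, so the forecast held. At the end of north-west, 27.3% stands as substrate and 52.2% as homo dimer. The ledger therefore has 20.5% as product, and the kept fraction makes that 16.8% target, against the 17.7% computed for north-west.

The neighbour flask is north-west with 0.0010 mM of free catalyst at the same temperature, so we carry the kept fraction over unchanged. With 17.6% substrate and 23.5% homo dimer, 59.0% is product, and the kept fraction gives 48.4% target; the computed flask holds 50.8%.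

The constants used here belong to no real substance; the result is computed.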